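**Retrosynthetic overview**
- The C2–aryl bond is the last C–C bond formed, by enantioselective rhodium-catalysed conjugate arylation of a 7-O-MOM-6,8-diprenylchromone with 4-methoxyphenylboronic acid; MOM removal ends the route.
- Ring C closes at O1–C2 from an enaminone of 2,4-dihydroxy-3,5-diprenylacetophenone (C2 from DMF dimethyl acetal, C3 from methyllithium on the ring A carboxyl carbon).
- Ring A is built, not substituted. The strategy rests on reading C6(prenyl)–C7(OH)–C8(prenyl) as the backbone of mirror-symmetric 1,3-diprenylacetone, and C5(H)–C4a with its two carboxyl-level neighbours C4 and C8a(–O1) as an ethoxymethylenemalonate. A [3+3] Michael–Claisen benzannulation joins C5–C6 and C8–C8a with no regiochemical choice.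
- Both prenyl groups are placed on sp3 carbon beforehand (double alkylation of dimethyl acetonedicarboxylate, then decarboxylation).
- Ring order: A (annulation), then C (chromone), then B (attached at C2).

Key step: step 3

Remark: flavanone numbering (O1, C2, C3, C4, C4a, C5 to C8, C8a) is used for ring atoms throughout; prenyl means 3-methylbut-2-en-1-yl; the target SMILES is read as the 2S enantiomer, and the target is referred to by its systematic name.

**Route**

Step 1
Reactants: 1 dimethyl 3-oxopentanedioate; 2 prenyl bromide (1-bromo-3-methylbut-2-ene, 2 equiv in total)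
Product: 4 dimethyl 2,4-bis(3-methylbut-2-en-1-yl)-3-oxopentanedioate (diastereomer mixture), via monoprenyl keto diester 3 (not isolated)
Conditions: NaH (1.05 equiv), THF, 0 °C, then 2 (1.0 equiv), 0 °C → rt; second portion of NaH (1.05 equiv) and 2 (1.0 equiv) in the same flask
Reagents that add atoms: none
Why: Stepwise SN2 C-alkylation of the sodium enolate of a β-keto diester; after the first prenylation the second deprotonation should occur at the unsubstituted, more acidic and less hindered α'-CH2, which puts one prenyl on each α-carbon, and the two stereocentres are destroyed in steps 2 and 3.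

Step 2
Reactants: 4 dimethyl 2,4-bis(3-methylbut-2-en-1-yl)-3-oxopentanedioate
Product: 6 2,10-dimethylundeca-2,9-dien-6-one (1,3-diprenylacetone), via keto diacid 5 (not isolated)
Conditions: NaOH (1 M aq, 3 equiv), MeOH, 0 °C → rt; then 1 M HCl to pH 3 at 0 °C, warm to 40 °C
Reagents that add atoms: none
Why: Ketonic hydrolysis, that is saponification of both esters and decarboxylation of the β-keto diacid through the cyclic six-membered transition state on mild acidification, with dilute base at low temperature to hold back retro-Claisen cleavage and without hot strong acid so that the trisubstituted alkenes are neither hydrated nor cyclised.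

Step 3
Reactants: 6 2,10-dimethylundeca-2,9-dien-6-one; 7 diethyl 2-(ethoxymethylidene)propanedioate (diethyl ethoxymethylenemalonate)
Product: 10 ethyl 2,4-dihydroxy-3,5-bis(3-methylbut-2-en-1-yl)benzoate, via alkylidenemalonate adduct 8 (not isolated), via cyclohexenedione ester 9 (not isolated)
Conditions: LiN(SiMe3)2 (1.1 equiv), THF, −78 °C; 7 (1.05 equiv), −78 → 0 °C; KOtBu (3 equiv), THF, 0 → 65 °C; cold 1 M HCl work-up
Reagents that add atoms: none
Why: Proposed new method: the preformed lithium enolate of ketone 6 should attack the ethoxymethylene carbon of 7 and lose ethoxide (conjugate addition–elimination, new C5–C6 bond) to give 8, and under excess tert-butoxide the other α-carbon of the ketone should then acylate the malonate ester that is fixed cis to the ketone chain, so that ring A closes at C8–C8a by a 6-exo-trig Dieckmann-type C-acylation and diketone 9 enolises twice to the arene. The closest known reaction types are the tert-butoxide-mediated Michael–Claisen synthesis of cyclohexane-1,3-diones from simple ketones and acrylates, the Michael–Dieckmann resorcinol synthesis from acetonedicarboxylate anions, and the condensation of ketone enolates with alkoxymethylenemalonates that normally ends at a 2-pyrone-3-carboxylate; what is untested is a simple dialkyl ketone as bis-nucleophile towards an alkoxymethylenemalonate with C-acylation as the closing event. No lasting stereocentre is formed, since the α-centres of 8 and 9 disappear on aromatisation. The selectivity needed is C- over O-acylation: lactonisation to the pyrone is reversible in the presence of the liberated ethoxide, whereas formation of the chelated resorcylate dianion is not, so excess base and heat should drain the equilibrium towards 10. Regiochemistry does not arise, because ketone 6 has two equivalent α-carbons and 7 two equivalent ester groups, so every pairing leads to the same arene and the ester left over ends up as C4. Because only ethanol is lost, the prenyl double bonds are never exposed to an oxidising agent.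

Step 4
Reactants: 10 ethyl 2,4-dihydroxy-3,5-bis(3-methylbut-2-en-1-yl)benzoate
Product: 11 2,4-dihydroxy-3,5-bis(3-methylbut-2-en-1-yl)benzoic acid
Conditions: NaOH (2 M aq, 8 equiv), EtOH, 75 °C, under nitrogen; then 1 M HCl to pH 3 at 0 °C
Reagents that add atoms: sodium hydroxide, [Na+].[OH-]
Why: Ester saponification by hydroxide addition–elimination at the acyl carbon, slowed by the two phenoxides but feasible with excess hydroxide on warming under inert gas, with cold acidification so that the β-resorcylic acid does not decarboxylate and the ortho-prenyl phenols do not cyclise to chromans.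

Step 5
Reactants: 11 2,4-dihydroxy-3,5-bis(3-methylbut-2-en-1-yl)benzoic acid
Product: 12 1-[2,4-dihydroxy-3,5-bis(3-methylbut-2-en-1-yl)phenyl]ethan-1-one
Conditions: MeLi (6 equiv), THF, 0 °C → rt; inverse quench into 1 M HCl at 0 °C
Reagents that add atoms: methyllithium, [Li]C
Why: Ketone synthesis by addition of an organolithium to a lithium carboxylate, in which three equivalents of MeLi remove the acidic protons and a fourth adds to give a geminal dialkoxide that is stable until the inverse acidic quench, so that over-addition is held back and the new methyl becomes C3.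

Step 6
Reactants: 12 1-[2,4-dihydroxy-3,5-bis(3-methylbut-2-en-1-yl)phenyl]ethan-1-one
Product: 13 1-[2-hydroxy-4-(methoxymethoxy)-3,5-bis(3-methylbut-2-en-1-yl)phenyl]ethan-1-one
Conditions: MOMCl (1.15 equiv), iPr2NEt (1.5 equiv), CH2Cl2, 0 °C → rt
Reagents that add atoms: chloromethyl methyl ether, COCCl
Why: O-alkylation with an α-chloro ether, selective for the 4-OH (future O7) because the 2-OH is held in a hydrogen bond to the acetyl carbonyl and is far less nucleophilic; the protection is needed because the amide acetal of step 7 would otherwise methylate this phenol.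

Step 7
Reactants: 13 1-[2-hydroxy-4-(methoxymethoxy)-3,5-bis(3-methylbut-2-en-1-yl)phenyl]ethan-1-one
Product: 15 7-(methoxymethoxy)-6,8-bis(3-methylbut-2-en-1-yl)-4H-chromen-4-one, via enaminone 14 (not isolated)
Conditions: Me2NCH(OMe)2 (3 equiv), toluene, 90 °C; concentrate; AcOH (10 equiv), toluene, 70 °C
Reagents that add atoms: N,N-dimethylformamide dimethyl acetal, COC(OC)N(C)C
Why: Condensation of the methyl ketone with the amide acetal gives the enaminone (C2 added), and weak acid promotes 6-endo addition of the 2-OH to the β-carbon followed by loss of dimethylamine (enaminone route to chromones, O1–C2 closure of ring C) under conditions mild enough to keep the MOM acetal and the prenyl groups.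

Step 8
Reactants: 15 7-(methoxymethoxy)-6,8-bis(3-methylbut-2-en-1-yl)-4H-chromen-4-one; 16 (4-methoxyphenyl)boronic acid
Product: 17 (2S)-7-(methoxymethoxy)-2-(4-methoxyphenyl)-6,8-bis(3-methylbut-2-en-1-yl)-2,3-dihydro-4H-chromen-4-one
Conditions: [Rh(OH)(cod)]2 (2.5 mol %), (S)-6,6'-dimethoxy-2,2'-bis[bis(3,4,5-trifluorophenyl)phosphino]-1,1'-biphenyl (5.5 mol %), 16 (3 equiv), toluene/H2O (10:1), 25–40 °C, no added base
Reagents that add atoms: none
Why: Hayashi–Miyaura-type asymmetric 1,4-addition with a monovalent rhodium hydroxo complex, in which the aryl–rhodium species from transmetallation inserts the chromone C2=C3 bond on the face left open by the axially chiral electron-poor bisphosphine and water releases the flavanone without base, so the C2 centre is set by the ligand (the S antipode is chosen by analogy with the facial preference of cyclic enones and is to be checked against the chiroptical signature of 2S-flavanones, the R ligand being used if the sense proves reversed) and is not eroded by retro-oxa-Michael opening.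

Step 9
Reactants: 17 (2S)-7-(methoxymethoxy)-2-(4-methoxyphenyl)-6,8-bis(3-methylbut-2-en-1-yl)-2,3-dihydro-4H-chromen-4-one
Product: 18 (2S)-7-hydroxy-2-(4-methoxyphenyl)-6,8-bis(3-methylbut-2-en-1-yl)-2,3-dihydro-4H-chromen-4-one (the target flavanone)
Conditions: HCl (3 M aq, 5 equiv), MeOH/THF (3:1), 20 °C
Reagents that add atoms: none
Why: Acid-catalysed solvolysis of the MOM acetal with methanol as formaldehyde acceptor, in the absence of base so that the 2S centre cannot racemise through chalcone opening, and with dilute acid at room temperature so that the 6- and 8-prenyl groups do not add to the freed 7-OH.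

**Compound list**
1 | dimethyl 3-oxopentanedioate | COC(=O)CC(=O)CC(=O)OC | starting material
2 | prenyl bromide (1-bromo-3-methylbut-2-ene) | CC(C)=CCBr | starting material
3 | dimethyl 2-(3-methylbut-2-en-1-yl)-3-oxopentanedioate (racemic) | COC(=O)CC(=O)C(CC=C(C)C)C(=O)OC | intermediate (not isolated)
4 | dimethyl 2,4-bis(3-methylbut-2-en-1-yl)-3-oxopentanedioate (diastereomer mixture) | COC(=O)C(CC=C(C)C)C(=O)C(CC=C(C)C)C(=O)OC | intermediate
5 | 2,4-bis(3-methylbut-2-en-1-yl)-3-oxopentanedioic acid | OC(=O)C(CC=C(C)C)C(=O)C(CC=C(C)C)C(=O)O | intermediate (not isolated)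
6 | 2,10-dimethylundeca-2,9-dien-6-one | CC(C)=CCCC(=O)CCC=C(C)C | intermediate
7 | diethyl 2-(ethoxymethylidene)propanedioate | CCOC=C(C(=O)OCC)C(=O)OCC | starting material
8 | diethyl 2-[7-methyl-2-(3-methylbut-2-en-1-yl)-3-oxooct-6-en-1-ylidene]propanedioate (racemic) | CCOC(=O)C(=CC(CC=C(C)C)C(=O)CCC=C(C)C)C(=O)OCC | intermediate (not isolated)
9 | ethyl 3,5-bis(3-methylbut-2-en-1-yl)-4,6-dioxocyclohex-1-ene-1-carboxylate (diastereomer mixture) | CCOC(=O)C1=CC(CC=C(C)C)C(=O)C(CC=C(C)C)C1=O | intermediate (not isolated)
10 | ethyl 2,4-dihydroxy-3,5-bis(3-methylbut-2-en-1-yl)benzoate | CCOC(=O)c1cc(CC=C(C)C)c(O)c(CC=C(C)C)c1O | intermediate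
11 | 2,4-dihydroxy-3,5-bis(3-methylbut-2-en-1-yl)benzoic acid | OC(=O)c1cc(CC=C(C)C)c(O)c(CC=C(C)C)c1O | intermediate
12 | 1-[2,4-dihydroxy-3,5-bis(3-methylbut-2-en-1-yl)phenyl]ethan-1-one | CC(=O)c1cc(CC=C(C)C)c(O)c(CC=C(C)C)c1O | intermediate
13 | 1-[2-hydroxy-4-(methoxymethoxy)-3,5-bis(3-methylbut-2-en-1-yl)phenyl]ethan-1-one | CC(=O)c1cc(CC=C(C)C)c(OCOC)c(CC=C(C)C)c1O | intermediate
14 | (E)-3-(dimethylamino)-1-[2-hydroxy-4-(methoxymethoxy)-3,5-bis(3-methylbut-2-en-1-yl)phenyl]prop-2-en-1-one | CN(C)/C=C/C(=O)c1cc(CC=C(C)C)c(OCOC)c(CC=C(C)C)c1O | intermediate (not isolated)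
15 | 7-(methoxymethoxy)-6,8-bis(3-methylbut-2-en-1-yl)-4H-chromen-4-one | O=c1ccoc2c(CC=C(C)C)c(OCOC)c(CC=C(C)C)cc12 | intermediate
16 | (4-methoxyphenyl)boronic acid | COc1ccc(B(O)O)cc1 | starting material
17 | (2S)-7-(methoxymethoxy)-2-(4-methoxyphenyl)-6,8-bis(3-methylbut-2-en-1-yl)-2,3-dihydro-4H-chromen-4-one | COc1ccc([C@@H]2CC(=O)c3cc(CC=C(C)C)c(OCOC)c(CC=C(C)C)c3O2)cc1 | intermediate
18 | (2S)-7-hydroxy-2-(4-methoxyphenyl)-6,8-bis(3-methylbut-2-en-1-yl)-2,3-dihydro-4H-chromen-4-one (the target flavanone) | COc1ccc([C@@H]2CC(=O)c3cc(CC=C(C)C)c(O)c(CC=C(C)C)c3O2)cc1 | target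

**Totals**
Total step count: 9. Longest linear sequence: 9 steps (from 1 to 18; compounds 2, 7 and 16 are bought).

**Steps most likely to fail**

Step 3 (Proposed new method). After the addition–elimination the material may stall as the delocalised anion of the alkylidenemalonate, or close through the enolate oxygen (lactonisation), without C-acylation taking over even on heating; self-aldol condensation of the ketone may also compete. The fallback uses known chemistry and gives up the de novo construction of ring A. It sets out from prenyl bromide 2 together with bought 1-(2,4-dihydroxyphenyl)ethan-1-one F1. Nuclear C-prenylation of the phenoxide with 2 (2.2 equiv) in 10% aqueous KOH at 0 °C → rt should give, after chromatographic separation from mono-C-prenylated, O-prenylated and geminally diprenylated isomers, acetophenone 12, where the route is rejoined. This phenoxide C-alkylation is expected to be low-yielding but is one step from bought materials.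

Step 5. Addition of MeLi to the poorly soluble, electron-rich trilithium salt may be sluggish or incomplete, and premature collapse of the dialkoxide would lead to over-addition. The fallback sets out from ester 10 and avoids both the free acid and the carboxylate addition. Acylation of excess NaCH2S(O)CH3 (from NaH and DMSO) by 10 in THF at rt should give the β-keto sulfoxide 1-[2,4-dihydroxy-3,5-bis(3-methylbut-2-en-1-yl)phenyl]-2-(methanesulfinyl)ethan-1-one F2. Reductive C–S cleavage with aluminium amalgam, Al(Hg), in aqueous THF at 0 °C → rt should then give 12, where the route is rejoined. Both operations are neutral to the prenyl alkenes.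

Step 8. Insertion into the electron-rich, 8-substituted chromone may be slow, so that protodeboronation of 16 outruns arylation, or the facial discrimination may be insufficient. The fallback sets out from acetophenone 13 and closes ring C at O1–C2 with ring B already in place. Claisen–Schmidt condensation of 13 with 4-methoxybenzaldehyde (KOH, EtOH, rt) should give the chalcone (E)-1-[2-hydroxy-4-(methoxymethoxy)-3,5-bis(3-methylbut-2-en-1-yl)phenyl]-3-(4-methoxyphenyl)prop-2-en-1-one F3. Oxa-Michael cyclisation (NaOAc, EtOH, reflux) should give the racemic flavanone, racemic 7-(methoxymethoxy)-2-(4-methoxyphenyl)-6,8-bis(3-methylbut-2-en-1-yl)-2,3-dihydro-4H-chromen-4-one F4. Preparative chromatography on a chiral stationary phase should deliver the 2S enantiomer, which is 17, where the route is rejoined. The 2R material can be re-equilibrated through F3 with NaOAc and resubmitted.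

**Further compounds**
F1 | step 3 | 1-(2,4-dihydroxyphenyl)ethan-1-one (bought) | CC(=O)c1ccc(O)cc1O
F2 | step 5 | 1-[2,4-dihydroxy-3,5-bis(3-methylbut-2-en-1-yl)phenyl]-2-(methanesulfinyl)ethan-1-one | CS(=O)CC(=O)c1cc(CC=C(C)C)c(O)c(CC=C(C)C)c1O
F3 | step 8 | (E)-1-[2-hydroxy-4-(methoxymethoxy)-3,5-bis(3-methylbut-2-en-1-yl)phenyl]-3-(4-methoxyphenyl)prop-2-en-1-one | COc1ccc(/C=C/C(=O)c2cc(CC=C(C)C)c(OCOC)c(CC=C(C)C)c2O)cc1
F4 | step 8 | racemic 7-(methoxymethoxy)-2-(4-methoxyphenyl)-6,8-bis(3-methylbut-2-en-1-yl)-2,3-dihydro-4H-chromen-4-one | COc1ccc(C2CC(=O)c3cc(CC=C(C)C)c(OCOC)c(CC=C(C)C)c3O2)cc1
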